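# Proposed total synthesis of CNP0343121.3 (16-hydroxy-16,17-dihydrogibberellin A4, C16 hydroxyl endo)

## Structural features

Gibberellane numbering is used: C18 (methyl) and C19 (carbonyl) sit on C4, C3 is the carbinol, the lactone oxygen is on C10, carboxyl C7 is on C6, and methyl C17 is on C16. The target is a C19 pentacycle made of cyclohexane ring A, cyclopentane ring B, cyclohexane ring C, cyclopentane ring D and the γ-lactone C19–O–C10. Ring A and the lactone together form a 6-oxabicyclo[3.2.1]octan-7-one (bridgeheads C4 and C10, one-atom bridge C5). Rings C and D form a bicyclo[3.2.1]octane (bridgeheads C8 and C13, one-atom bridge C14), and ring B consists only of the edge C5–C10 of the first cage, the edge C8–C9 of the second, the carbon C6 and the bond C9–C10. There are nine stereocentres, seven of them contiguous (C3, C4, C5, C10, C9, C8, C6), and C4, C8, C10 and C16 are fully substituted. The A/B junction is trans (H5 and the C10 oxygen on opposite faces), H9 is cis to C15, and C7 is trans to both C4 and C14, so the given C6 configuration is the thermodynamic one. At C16 the SMILES places methyl exo (syn to C14) and hydroxyl endo (towards C12), which is the opposite of what an oxygen reagent attacking the exo face of a 16-ene would give; the fragile points are the β-hydroxy lactone C3–C4–C19 (retro-aldol in base), the tertiary carbinol C16 (ionisation and skeletal shift in acid) and the enolisable C6. The real difficulty is ring B, above all the bond between the fully substituted, oxygen-bearing C10 and the neopentyl methine C9 across a trans A/B junction; the key step exploits two facts: C10 is a bridgehead of the lactone cage, so a radical there cannot invert, and C9 lies on the three-carbon bridge of the carbocyclic cage, one face of which is covered by the endo substituent on C16.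

## Logic of the disconnections

In one sentence: ring B is closed last, by 5-exo addition of a bridgehead radical at C10 of a finished lactone cage to C9 of a finished bicyclo[3.2.1]octenone cage that hangs on the same carbon C6.

**27 from 26, 25, 24, 23.** No skeletal bond is cut. The three silicon-based groups are put back (26), C6 is left open as an epimer mixture (25), and a carbonyl group is added at C12 by way of its enol triflate (24, 23). This ketone is the only auxiliary function of the plan. It makes C9 an acceptor and C13 a donor. The demand is that it be removed without touching the lactone, and that C6 be equilibrated at a stage where C6–H is the only acidic hydrogen.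

**23 from 22 (key).** The bond C9–C10 is cut and ring B opens. The pentacycle falls into two independent bicyclo[3.2.1]octane cages hinged on C6. C9 disappears as a stereocentre and the trans A/B problem is handed to a rigid cage. The demand is that a radical at the bridgehead C10 close a strained five-membered ring faster than it is quenched.

**22 from 21 and 19.** C10–Se is exchanged for C10–OMe, a group that survives oxidations, and C13–C16 is cut (aldol retron C16–OH / C12=O). Ring D and the stereocentres C13 and C16 vanish. The demand is that the ketol form against a reversible equilibrium with the hydroxyl endo, and that it be trapped as a silyl ether.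

**19 from 18 and 17.** These are functional group changes only. C12=O comes from the single allylic CH2 of the ring C alkene, and the C16 ketone comes from a terminal allyl group. The demand is chemoselection between a terminal and a ring alkene.

**17 from 14.** C6–C8 is cut by a [3,3] retron (γ,δ-unsaturated acid C7–C6–C8–C9=C11). The congested bond between tertiary C6 and quaternary C8 becomes an ester C–O bond, and C8 is traced back to a carbinol. The demand is suprafacial chirality transfer; C6 need not be controlled.

**14 from 10 and 13.** The ester bond C7–O is cut. This is the convergent point and joins two halves of similar size.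

**10 from 9, 8, 7, 6.** C5–C6 is cut (radical allyl transfer followed by cleavage of the terminal carbon), and the C3 carbinol is traced to a ketone. The demand is that carbon enter at C5 from the lactone side of the one-atom bridge and that hydride reach C3 equatorially.

**6 from 5.** C10–O and C5–I are cut (halolactonisation retron across an enol ether C5=C10). The cage, C10 and C5 disappear. The demand is that the electrophile choose the enol ether that has the carboxamide within reach.

**5 from 3, then 1 and 2.** C4–C18 is cut and ring A is rearomatised. All seven ring A/lactone carbons with both oxygens at C3 and C10 are present in a commercial benzoic acid. The demand is facial control at C4 by the amide auxiliary.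

**13 from 12 and 11.** The carbinol is traced to an enone, and C8–C15 is cut to a vinylogous ester and an allyl nucleophile.

## Other disconnections considered

**Alternative 1:** (the first that comes to mind) cut C16–O. The target is formally the hydrate of the 16-ene A1, which would be reached by a linear hydrofluorene-type build-up with ring A annulated last. The forward key step is Markovnikov hydration of A1, by Mukaiyama hydration or oxymercuration. A1 already holds all five rings and eight of the nine stereocentres, so the cut simplifies nothing. In addition, a tertiary C16 radical or cation should be captured by oxygen on the open exo face, which should give the 16-epimer A2 rather than the endo carbinol. Correction would cost cleavage to the 16-ketone and a methyl addition in the presence of lactone, ester and free hydroxyl.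

**Alternative 2:** cut C6–C8 and reconnect C7–C8, so that ring B comes from a six-membered ring as in the biosynthesis from ent-kauranoids. The forward key step is a photochemical Wolff rearrangement of the α-diazo ketone A3 in aqueous solvent: C8 migrates from C7 to C6 and the ketene is hydrated to the C7 acid. The step is mechanistically sound, but A3 contains the same lactone cage, the same C9–C10 bond and the same C/D cage as the target. The hard bonds therefore remain, and three or four redox and diazo-transfer steps are added. Kinetic protonation of the ketene-derived enol from the open face would also place C7 on the hindered face.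

**Alternative 3:** cut C4–C5 and C10–O together. The forward key step is oxidation of the α-methyl β-keto ester A4 with Mn(OAc)3. The C4 radical attacks C5 of the ring B alkene (6-endo), the tertiary C10 radical is oxidised, and the ester closes the lactone. This fits the C3 oxygen and the γ-lactone well and needs only one asymmetric step. Its weakness is that the side chain sits on planar C10, so the face of attack at C5 depends wholly on C6. In A4 the hydrogen on C6 is both allylic and α to the ester, so base moves the alkene into conjugation. If C7 is stored as a protected alcohol, C6 must be set kinetically, and the sigmatropic step that would do this is expected (boat for the Z and chair for the E ketene acetal of cyclohexenyl esters) to favour the wrong relative configuration. The repairs make the route longer than the chosen one.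

Key step: step 16

## Remarks

- Assumption: the (R)-auxiliary 2 is taken to direct iodomethane to the face of enolate 4 that gives C4 as drawn in 5. If the sense were opposite, the equally commercial (S)-enantiomer would be used.
- Compounds 16–25 are carried as mixtures of C6 epimers. Their SMILES leave C6 open, and step 19 funnels them into one configuration.

## Steps

Step 1
Reactants: 1 2,5-dimethoxybenzoic acid; 2 (R)-2-(methoxymethyl)pyrrolidine
Product: 3 [(R)-2-(methoxymethyl)pyrrolidin-1-yl](2,5-dimethoxyphenyl)methanone
Conditions: EDC·HCl, HOBt, i-Pr2NEt, CH2Cl2, rt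
Reagents that add atoms: none
Why: Carbodiimide amide coupling; it installs the proline-derived auxiliary needed for facial control in step 2 and creates no stereocentre.

Step 2
Reactants: 3 benzamide
Product: 5 [(R)-2-(methoxymethyl)pyrrolidin-1-yl][(1S)-2,5-dimethoxy-1-methylcyclohexa-2,5-dien-1-yl]methanone, via potassium enolate 4 (not isolated)
Conditions: K, NH3(l)/THF, t-BuOH (1 equiv), −78 °C; piperylene; MeI, −78 °C
Reagents that add atoms: iodomethane (CI)
Why: Asymmetric Birch reductive alkylation: the acceptor-bearing C4 and the para carbon C1 become sp3 while both methoxy groups stay on the alkenes C2=C3 and C5=C10. The chelated amide enolate 4 should be methylated on the face left open by the methoxymethyl arm, which sets the quaternary C4.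

Step 3
Reactants: 5 diene amide
Product: 6 8-iodo-5-methoxy-1-methyl-6-oxabicyclo[3.2.1]octane-2,7-dione (iodine on C5, anti to the lactone bridge; methoxy on C10; ketone at C3)
Conditions: NIS (1.05 equiv), THF/H2O 10:1, 0 °C; then 0.5 M HCl, rt
Reagents that add atoms: N-iodosuccinimide (O=C1CCC(=O)N1I); water (O)
Why: Iodolactonisation of an enol ether: iodonium adds to the nucleophilic C5, and the amide oxygen captures the C10 oxocarbenium ion on the face of C19 (five-membered ring, anti addition), fixing C10. Water hydrolyses the iminium ether and frees the auxiliary, and dilute acid turns the C2=C3 enol ether into the C3 ketone. The second enol ether has no internal nucleophile in reach (only a four-membered ring), so its iodonium formation should be unproductive.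

Step 4
Reactants: 6 iodide
Product: 7 8-allyl-5-methoxy-1-methyl-6-oxabicyclo[3.2.1]octane-2,7-dione (allyl on C5, syn to the lactone bridge)
Conditions: allyltributylstannane, AIBN, PhH, 80 °C
Reagents that add atoms: allyltributylstannane (C=CC[Sn](CCCC)(CCCC)CCCC)
Why: Keck radical allylation: the C5 radical on the one-atom bridge should be attacked from the side of the flat, hydrogen-free lactone bridge rather than from the side of the C1–C3 bridge with its axial hydrogens. This puts C6 where the target needs it and sets C5.

Step 5
Reactants: 7 keto lactone
Product: 8 8-allyl-2-hydroxy-5-methoxy-1-methyl-6-oxabicyclo[3.2.1]octan-7-one (3β-OH, axial, trans to C19)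
Conditions: L-Selectride, THF, −78 °C; H2O
Reagents that add atoms: none
Why: A bulky trialkylborohydride attacks a chair cyclohexanone equatorially and should give the axial 3β-alcohol (cis to C18, anti to C19). At −78 °C the ketone reacts ahead of the hindered lactone.

Step 6
Reactants: 8 alcohol
Product: 9 tert-butyldimethylsilyl ether of 8
Conditions: TBSOTf, 2,6-lutidine, CH2Cl2, 0 °C
Reagents that add atoms: tert-butyldimethylsilyl trifluoromethanesulfonate (CC(C)(C)[Si](C)(C)OS(=O)(=O)C(F)(F)F)
Why: Silylation under non-basic conditions blocks the retro-aldol of the β-hydroxy lactone and shields C3 from the later oxidations.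

Step 7
Reactants: 9 allyl compound
Product: 10 2-[2-(tert-butyldimethylsilyloxy)-5-methoxy-1-methyl-7-oxo-6-oxabicyclo[3.2.1]octan-8-yl]acetic acid (C5–C6H2–C7OOH)
Conditions: RuCl3 (cat.), NaIO4, CCl4/MeCN/H2O, rt
Reagents that add atoms: sodium periodate ([Na+].[O-]I(=O)(=O)=O); water (O)
Why: Oxidative cleavage of the terminal alkene by RuO4 made in the flask gives the acid directly. Silyl ether, lactone and mixed ketal are inert to it.

Step 8
Reactants: 11 3-ethoxycyclohex-2-en-1-one
Product: 12 3-(prop-2-enyl)cyclohex-2-en-1-one
Conditions: allylmagnesium bromide, THF, 0 °C; 1 M HCl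
Reagents that add atoms: allylmagnesium bromide (C=CC[Mg]Br)
Why: Stork–Danheiser sequence: 1,2-addition to the vinylogous ester and acid-induced loss of ethanol transpose the enone and place C15–C17 on C8.

Step 9
Reactants: 12 enone
Product: 13 (R)-3-(prop-2-enyl)cyclohex-2-en-1-ol
Conditions: (S)-2-methyl-CBS-oxazaborolidine (10 mol%), BH3·SMe2, THF, −20 °C; MeOH
Reagents that add atoms: none
Why: Corey–Bakshi–Shibata reduction: the alkenyl side acts as the large group, so the (S)-catalyst should give the (R)-carbinol (C11), the source of the C8 configuration.

Step 10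
Reactants: 10 acid; 13 allylic alcohol
Product: 14 (R)-3-allylcyclohex-2-enyl ester of 10
Conditions: EDC·HCl, DMAP, CH2Cl2, 0 °C to rt
Reagents that add atoms: none
Why: Steglich-type esterification of an unhindered acetic acid side chain with a secondary allylic alcohol; no stereocentre is touched.

Step 11
Reactants: 14 allylic ester
Product: 17 2-(trimethylsilyl)ethyl ester of the rearranged acid (C6 joined to quaternary C8, which bears allyl; ring C alkene C9=C11; C6 epimers), via silyl ketene acetal 15 (not isolated), via carboxylic acid 16 (not isolated)
Conditions: KHMDS, TMSCl, toluene/THF, −78 to 60 °C; 1 M HCl; then Me3SiCH2CH2OH, EDC·HCl, DMAP, CH2Cl2, rt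
Reagents that add atoms: 2-(trimethylsilyl)ethanol (OCC[Si](C)(C)C)
Why: Ireland–Claisen rearrangement: the suprafacial [3,3] shift forms C6–C8 on the ring face that carried the C11 oxygen, so the (R)-carbinol is translated into the required quaternary C8. The intramolecular mode is what makes the tertiary–quaternary bond accessible. C6 depends on the chair/boat balance and is deliberately left to step 19.

Step 12
Reactants: 17 diene ester
Product: 18 methyl ketone (C8–C15H2–C16(=O)–C17H3)
Conditions: PdCl2 (10 mol%), CuCl, O2, DMF/H2O, rt
Reagents that add atoms: water (O)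
Why: Tsuji–Wacker oxidation is selective for the terminal monosubstituted alkene. The ring alkene next to the quaternary C8 is internal and hindered.

Step 13
Reactants: 18 alkene
Product: 19 enone (C12=O, C9=C11)
Conditions: Rh2(cap)4 (1 mol%), t-BuOOH, K2CO3, CH2Cl2, rt
Reagents that add atoms: tert-butyl hydroperoxide (CC(C)(C)OO)
Why: Catalytic allylic oxidation: C12 is the only allylic CH2 because the other allylic position is the quaternary C8, so a single enone should form.

Step 14
Reactants: 19 enone methyl ketone
Product: 21 triethylsilyl ether of the bicyclo[3.2.1]oct-3-en-2-one ketol (ring D closed; C16 methyl exo, silyloxy endo), via ketol 20 (not isolated)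
Conditions: KOt-Bu (0.1 equiv), t-BuOH/THF, 0 °C; then TESOTf, 2,6-lutidine, CH2Cl2, 0 °C
Reagents that add atoms: triethylsilyl trifluoromethanesulfonate (CC[Si](CC)(CC)OS(=O)(=O)C(F)(F)F)
Why: Intramolecular aldol, 5-(enolexo)-exo-trig: C13 is the only enolisable position of the enone and must bond cis to C15, which sets C13. The closure places the C16 oxygen next to the C12 oxygen (cation bridge, then hydrogen bond) and the larger methyl on the open exo side, which sets C16 as in the target. Dehydration would need a bridgehead alkene, and silylation removes the way back.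

Step 15
Reactants: 21 methoxy lactone
Product: 22 C10 phenylselenide (phenylselanyl in place of methoxy at the bridgehead)
Conditions: PhSeSiMe3 (1.2 equiv), TMSOTf (10 mol%), CH2Cl2, −78 to −40 °C
Reagents that add atoms: trimethyl(phenylselanyl)silane (C[Si](C)(C)[Se]c1ccccc1)
Why: Lewis acid exchange of an O,O-acetal for an O,Se-acetal, running through the ring-opened methoxy-oxocarbenium silyl carboxylate and reclosure. Only the cage with the lactone oxygen cis to C19 can form, so C10 is unchanged.

Step 16
Reactants: 22 selenide
Product: 23 pentacyclic 12-ketone (ring B closed; C6 epimers)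
Conditions: Bu3SnH (syringe pump), AIBN, PhH (3 mM), 80 °C
Reagents that add atoms: none
Why: The stannyl radical abstracts the phenylselanyl group and gives the tertiary α-acyloxy radical at the bridgehead C10, which is nucleophilic and adds to C9, the β-carbon of the electron-poor enone; the α-keto radical at C11 then takes hydrogen from the stannane. This is a reductive Giese-type conjugate cyclisation from an O,Se-acetal, a known reaction type. Ring B closes in the 5-exo-trig mode (C10, C5, C6, C8, C9 in the ring, C11 outside), and 6-endo attack at C11 is opposed by polarity and by geometry. C10 cannot invert because the lactone bridge holds it pyramidal with its orbital pointing exo, so the oxygen stays on the face of C19 and the A/B junction must come out trans. A free ketyl of an open C10 keto ester would be expected to close to the cis-hydrindane instead. C9 is set by the carbocyclic cage: the face syn to the C15–C16 bridge is covered by the endo triethylsilyloxy group, so C10 enters from the face syn to C14 and H9 ends cis to C15. The selectivity needed is cyclisation over hydrogen transfer to C10, and it is served by matched polarity, high dilution and slow addition of the stannane. C6 is not controlled here and is corrected in step 19.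

Step 17
Reactants: 23 ketone
Product: 24 C11=C12 enol triflate
Conditions: KHMDS (1.05 equiv), PhNTf2, THF, −78 °C
Reagents that add atoms: N-phenylbis(trifluoromethanesulfonimide) (O=S(=O)(N(c1ccccc1)S(=O)(=O)C(F)(F)F)C(F)(F)F)
Why: The ketone can enolise only towards C11 because C13 is a bridgehead, and the silyl ether on C16 rules out a retro-aldol. A planar enol triflate avoids building a new tetrahedral centre beside the endo silyloxy group.

Step 18
Reactants: 24 enol triflate
Product: 25 saturated pentacycle (C11 and C12 as CH2)
Conditions: H2 (1 atm), PtO2, NaHCO3, EtOAc, rt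
Reagents that add atoms: none
Why: Hydrogenolysis of the vinyl C–O bond and saturation of the alkene over platinum remove the auxiliary C12 oxygen in one operation. No stereocentre is formed and no other reducible group is present.

Step 19
Reactants: 25 C6 epimer mixture
Product: 26 single 6β-ester (C7 trans to C4 and to C14)
Conditions: KOt-Bu (0.2 equiv), t-BuOH/THF, 40 °C
Reagents that add atoms: none
Why: Thermodynamic epimerisation through the ester enolate: C6–H is the only acidic hydrogen in 25. The ester should settle trans to both neighbouring α-face substituents, the C5–C4 and C8–C14 bonds, so both epimers converge on the target configuration.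

Step 20
Reactants: 26 protected compound
Product: 27 target, CNP0343121.3
Conditions: Bu4NF, AcOH, THF, 40 °C; citric acid work-up
Reagents that add atoms: none
Why: Fluoride cleaves both silyl ethers and fragments the 2-(trimethylsilyl)ethyl ester in one step. The acetic acid buffer keeps the C3 alkoxide from starting a retro-aldol, and no acid strong enough to ionise C16 is present.

## Compound list

1 | 2,5-dimethoxybenzoic acid | COc1ccc(OC)c(C(=O)O)c1 | starting material
2 | (R)-2-(methoxymethyl)pyrrolidine | COC[C@H]1CCCN1 | starting material
3 | [(R)-2-(methoxymethyl)pyrrolidin-1-yl](2,5-dimethoxyphenyl)methanone | COC[C@H]1CCCN1C(=O)c1cc(OC)ccc1OC | intermediate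
4 | potassium amide enolate of the 1,4-dihydroarene | COC[C@H]1CCCN1C([O-])=C1C(OC)=CCC(OC)=C1.[K+] | intermediate
5 | auxiliary amide of (1S)-2,5-dimethoxy-1-methylcyclohexa-2,5-diene-1-carboxylic acid | C[C@@]1(C(=O)N2CCC[C@@H]2COC)C(OC)=CCC(OC)=C1 | intermediate
6 | 8-iodo-5-methoxy-1-methyl-6-oxabicyclo[3.2.1]octane-2,7-dione | C[C@@]12C(=O)O[C@@](OC)(CCC1=O)[C@H]2I | intermediate
7 | 8-allyl-5-methoxy-1-methyl-6-oxabicyclo[3.2.1]octane-2,7-dione | C[C@@]12C(=O)O[C@@](OC)(CCC1=O)[C@@H]2CC=C | intermediate
8 | 8-allyl-2-hydroxy-5-methoxy-1-methyl-6-oxabicyclo[3.2.1]octan-7-one | C[C@@]12C(=O)O[C@@](OC)(CC[C@@H]1O)[C@@H]2CC=C | intermediate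
9 | tert-butyldimethylsilyl ether of 8 | C[C@@]12C(=O)O[C@@](OC)(CC[C@@H]1O[Si](C)(C)C(C)(C)C)[C@@H]2CC=C | intermediate
10 | ring A/lactone acetic acid | C[C@@]12C(=O)O[C@@](OC)(CC[C@@H]1O[Si](C)(C)C(C)(C)C)[C@@H]2CC(=O)O | intermediate
11 | 3-ethoxycyclohex-2-en-1-one | CCOC1=CC(=O)CCC1 | starting material
12 | 3-(prop-2-enyl)cyclohex-2-en-1-one | C=CCC1=CC(=O)CCC1 | intermediate
13 | (R)-3-(prop-2-enyl)cyclohex-2-en-1-ol | O[C@@H]1CCCC(CC=C)=C1 | intermediate
14 | ester of 10 with 13 | C[C@@]12C(=O)O[C@@](OC)(CC[C@@H]1O[Si](C)(C)C(C)(C)C)[C@@H]2CC(=O)O[C@@H]1CCCC(CC=C)=C1 | intermediate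
15 | (Z)-trimethylsilyl ketene acetal of 14 | C[C@@]12C(=O)O[C@@](OC)(CC[C@@H]1O[Si](C)(C)C(C)(C)C)[C@@H]2/C=C(\O[Si](C)(C)C)O[C@@H]1CCCC(CC=C)=C1 | intermediate
16 | rearranged carboxylic acid (C6 epimers) | C[C@@]12C(=O)O[C@@](OC)(CC[C@@H]1O[Si](C)(C)C(C)(C)C)[C@@H]2C(C(=O)O)[C@]1(CC=C)C=CCCC1 | intermediate
17 | 2-(trimethylsilyl)ethyl ester of 16 | C[C@@]12C(=O)O[C@@](OC)(CC[C@@H]1O[Si](C)(C)C(C)(C)C)[C@@H]2C(C(=O)OCC[Si](C)(C)C)[C@]1(CC=C)C=CCCC1 | intermediate
18 | methyl ketone | C[C@@]12C(=O)O[C@@](OC)(CC[C@@H]1O[Si](C)(C)C(C)(C)C)[C@@H]2C(C(=O)OCC[Si](C)(C)C)[C@]1(CC(C)=O)C=CCCC1 | intermediate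
19 | enone methyl ketone | C[C@@]12C(=O)O[C@@](OC)(CC[C@@H]1O[Si](C)(C)C(C)(C)C)[C@@H]2C(C(=O)OCC[Si](C)(C)C)[C@]1(CC(C)=O)C=CC(=O)CC1 | intermediate
20 | bicyclo[3.2.1]octenone ketol | C[C@@]12C(=O)O[C@@](OC)(CC[C@@H]1O[Si](C)(C)C(C)(C)C)[C@@H]2C(C(=O)OCC[Si](C)(C)C)[C@]12C=CC(=O)[C@H](C1)[C@@](C)(O)C2 | intermediate
21 | triethylsilyl ether of 20 | C[C@@]12C(=O)O[C@@](OC)(CC[C@@H]1O[Si](C)(C)C(C)(C)C)[C@@H]2C(C(=O)OCC[Si](C)(C)C)[C@]12C=CC(=O)[C@H](C1)[C@@](C)(O[Si](CC)(CC)CC)C2 | intermediate
22 | C10 phenylselenide | C[C@@]12C(=O)O[C@@]([Se]c3ccccc3)(CC[C@@H]1O[Si](C)(C)C(C)(C)C)[C@@H]2C(C(=O)OCC[Si](C)(C)C)[C@]12C=CC(=O)[C@H](C1)[C@@](C)(O[Si](CC)(CC)CC)C2 | intermediate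
23 | pentacyclic 12-ketone (C6 epimers) | C[C@@]12C(=O)O[C@]3(CC[C@@H]1O[Si](C)(C)C(C)(C)C)[C@@H]1CC(=O)[C@@H]4C[C@]1(C[C@]4(C)O[Si](CC)(CC)CC)C(C(=O)OCC[Si](C)(C)C)[C@@H]32 | intermediate
24 | C11=C12 enol triflate (C6 epimers) | C[C@@]12C(=O)O[C@]3(CC[C@@H]1O[Si](C)(C)C(C)(C)C)[C@@H]1C=C(OS(=O)(=O)C(F)(F)F)[C@@H]4C[C@]1(C[C@]4(C)O[Si](CC)(CC)CC)C(C(=O)OCC[Si](C)(C)C)[C@@H]32 | intermediate
25 | saturated pentacycle (C6 epimers) | C[C@@]12C(=O)O[C@]3(CC[C@@H]1O[Si](C)(C)C(C)(C)C)[C@@H]1CC[C@@H]4C[C@]1(C[C@]4(C)O[Si](CC)(CC)CC)C(C(=O)OCC[Si](C)(C)C)[C@@H]32 | intermediate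
26 | 6β-ester, fully protected target | C[C@@]12C(=O)O[C@]3(CC[C@@H]1O[Si](C)(C)C(C)(C)C)[C@@H]1CC[C@@H]4C[C@]1(C[C@]4(C)O[Si](CC)(CC)CC)[C@@H](C(=O)OCC[Si](C)(C)C)[C@@H]32 | intermediate
27 | CNP0343121.3 | C[C@@]12C(=O)O[C@]3(CC[C@@H]1O)[C@@H]1CC[C@@H]4C[C@]1(C[C@]4(C)O)[C@@H](C(=O)O)[C@@H]32 | target

## Step count and least certain steps

Total: 20 steps. Longest linear sequence: 18 steps (steps 1–7 and 10–20); steps 8 and 9 form the short branch.

**Step 16 (key).** The most likely failure is hydrogen transfer from the stannane to the C10 radical before ring closure. The closure builds a strained trans-fused five-membered ring between two bulky cages, and the C6 epimer that carries C7 on the face of C4 and C14 meets extra strain.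

The fallback generates the same radical without any hydrogen-atom donor. It sets out from 21:
- Hydrolysis of the mixed ketal (LiBF4, wet MeCN) gives the lactol F1.
- Acylation with methyl chlorooxoacetate (Et3N, DMAP) gives the mixed oxalate F2.
- Saponification with CsOH gives the caesium oxalate F3.
- Irradiation of F3 with Ir[dF(CF3)ppy]2(dtbbpy)PF6 and blue light in DME/DMF/H2O expels two molecules of CO2. The lifetime of the C10 radical is then limited only by the cyclisation, and the resulting enolate is protonated by water.

The route is rejoined at 23.

**Step 15.** Two things may go wrong: conjugate addition of the selenium nucleophile to the enone, and loss of the tertiary silyl ether under the Lewis acid. Both take the acceptor or the protection away just before the key step.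

The fallback avoids a nucleophilic chalcogen. It sets out from 21:
- Zinc-catalysed exchange with acetyl chloride (ZnBr2, cat., CH2Cl2) gives the bridgehead chloride F4.
- F4 is used crude under the stannane conditions of step 16.

The route is rejoined at 23 and compound 22 is bypassed.

**Step 14.** The ketone–ketone aldol may lie on the side of the open diketone. On long exposure to base, a slow irreversible Michael addition of the methyl ketone enolate (C17) to C9 may also drain the material.

The fallback makes the C13 enolate irreversibly and regiospecifically. It sets out from 17: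
- Allylic oxidation is run first and gives the allyl enone F5.
- Deprotonation at C13 (LiHMDS) and bromination with NBS give the bromo enone F6.
- Tsuji–Wacker oxidation gives the bromo diketone F7.
- SmI2 in THF at −78 °C performs an intramolecular Reformatsky-type aldol through a chelate of trivalent samarium between the C12 and C16 oxygens. The chelate holds the aldolate and favours the endo oxygen.

The route is rejoined at 20.

**Step 3.** Competing iodination of the less hindered C2=C3 enol ether may consume the reagent and give mixtures.

The fallback lets both enol ethers react and then corrects. It sets out from 5: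
- NIS (2.2 equiv) in wet THF gives the diiodide F8.
- Triphenylphosphine in THF/MeOH removes only the iodine α to the C3 ketone (through the enol phosphonium salt), while the hindered C5 iodide is left alone.

The route is rejoined at 6.

## Further compounds

F1 | step 16 | C10 lactol (hydroxy in place of methoxy in 21) | C[C@@]12C(=O)O[C@@](O)(CC[C@@H]1O[Si](C)(C)C(C)(C)C)[C@@H]2C(C(=O)OCC[Si](C)(C)C)[C@]12C=CC(=O)[C@H](C1)[C@@](C)(O[Si](CC)(CC)CC)C2
F2 | step 16 | C10 methyl oxalate | C[C@@]12C(=O)O[C@@](OC(=O)C(=O)OC)(CC[C@@H]1O[Si](C)(C)C(C)(C)C)[C@@H]2C(C(=O)OCC[Si](C)(C)C)[C@]12C=CC(=O)[C@H](C1)[C@@](C)(O[Si](CC)(CC)CC)C2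
F3 | step 16 | C10 caesium oxalate | C[C@@]12C(=O)O[C@@](OC(=O)C(=O)[O-])(CC[C@@H]1O[Si](C)(C)C(C)(C)C)[C@@H]2C(C(=O)OCC[Si](C)(C)C)[C@]12C=CC(=O)[C@H](C1)[C@@](C)(O[Si](CC)(CC)CC)C2.[Cs+]
F4 | step 15 | C10 bridgehead chloride | C[C@@]12C(=O)O[C@@](Cl)(CC[C@@H]1O[Si](C)(C)C(C)(C)C)[C@@H]2C(C(=O)OCC[Si](C)(C)C)[C@]12C=CC(=O)[C@H](C1)[C@@](C)(O[Si](CC)(CC)CC)C2
F5 | step 14 | allyl enone | C[C@@]12C(=O)O[C@@](OC)(CC[C@@H]1O[Si](C)(C)C(C)(C)C)[C@@H]2C(C(=O)OCC[Si](C)(C)C)[C@]1(CC=C)C=CC(=O)CC1
F6 | step 14 | 13-bromo allyl enone | C[C@@]12C(=O)O[C@@](OC)(CC[C@@H]1O[Si](C)(C)C(C)(C)C)[C@@H]2C(C(=O)OCC[Si](C)(C)C)[C@]1(CC=C)C=CC(=O)C(Br)C1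
F7 | step 14 | 13-bromo enone methyl ketone | C[C@@]12C(=O)O[C@@](OC)(CC[C@@H]1O[Si](C)(C)C(C)(C)C)[C@@H]2C(C(=O)OCC[Si](C)(C)C)[C@]1(CC(C)=O)C=CC(=O)C(Br)C1
F8 | step 3 | 3,8-diiodo-5-methoxy-1-methyl-6-oxabicyclo[3.2.1]octane-2,7-dione | C[C@@]12C(=O)O[C@@](OC)(CC(I)C1=O)[C@H]2I
A1 | alternative 1 | 16-ene (gibberellin A4) | C[C@@]12C(=O)O[C@]3(CC[C@@H]1O)[C@@H]1CC[C@@H]4C[C@]1(CC4=C)[C@@H](C(=O)O)[C@@H]32
A2 | alternative 1 | 16-epimer of the target (hydroxyl exo) | C[C@@]12C(=O)O[C@]3(CC[C@@H]1O)[C@@H]1CC[C@@H]4C[C@]1(C[C@@]4(C)O)[C@@H](C(=O)O)[C@@H]32
A3 | alternative 2 | 6-diazo-7-ketone with six-membered ring B | C[C@@]12C(=O)O[C@]3(CC[C@@H]1O)[C@@H]1CC[C@@H]4C[C@]1(C[C@]4(C)O)C(=O)C(=[N+]=[N-])[C@@H]32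
A4 | alternative 3 | tricyclic C5=C10 alkene with α-methyl β-keto ester chain on C10 | CC(C(=O)OC(C)(C)C)C(=O)CCC1=C[C@H](C(=O)OC)[C@@]23C[C@](C)(O)[C@@H](C2)CC[C@@H]13
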